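The route rests on cutting ring C at C3–C4 and O1–C2. In the flavanone, O1, C2, C3 and C4 tie C8a to C4a of ring A, and the C7 oxygen stands para to C4a, so positive charge at C4 is spread over ring A as in an ortho-quinone methide. A salicylaldehyde dimethyl acetal (free phenol at the future O1, TIPS on the C7 oxygen) is ionised by a confined chiral Brønsted acid and adds across a ring B styrene. This one operation makes both bonds, closes ring C and sets C2 as S. The styrene carries bromine where the nucleophilic prenyl group will later be installed by Stille coupling.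

Key step: step 6

Assumption: the sense of induction of the confined acid with this new pair of partners cannot be derived from a model, so the route is written for the enantiomer of the acid that gives 2S; the first assay shows which one that is.

Step 1
Reactants: 1 2,4-dihydroxybenzaldehyde
Product: 2 2-hydroxy-4-(triisopropylsilyloxy)benzaldehyde
Conditions: TIPSCl (1.05 equiv), imidazole (2 equiv), DMF, 0 °C to rt
Reagents that add atoms: triisopropylsilyl chloride, CC(C)[Si](Cl)(C(C)C)C(C)C
Why: Imidazole-promoted silyl ether formation; the 2-OH is locked in a hydrogen bond to the neighbouring aldehyde, so the bulky chlorosilane should take only the more acidic, unhindered 4-OH.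

Step 2
Reactants: 2 2-hydroxy-4-(triisopropylsilyloxy)benzaldehyde
Product: 3 2-(dimethoxymethyl)-5-(triisopropylsilyloxy)phenol
Conditions: HC(OMe)3 (3 equiv), TsOH·H2O (1 mol %), MeOH, rt; solid NaHCO3, filter, evaporate, short plug of basic alumina, use at once
Reagents that add atoms: trimethyl orthoformate, COC(OC)OC; methanol (solvent, in exchange with the orthoester), CO
Why: Acid-catalysed acetalisation driven by the orthoester as water scavenger; quenching with a solid inorganic base means the labile free-phenol acetal is never concentrated with acid and carries no amine that would neutralise the catalyst of step 6.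

Step 3
Reactants: 4 3-bromo-4,5-dihydroxybenzaldehyde
Product: 5 3-bromo-5-hydroxy-4-methoxybenzaldehyde
Conditions: MeI (1.05 equiv), Li2CO3 (1.1 equiv), DMF, 40 °C
Reagents that add atoms: iodomethane, CI
Why: Williamson ether synthesis under mono-deprotonation control; the 4-OH (para to CHO, ortho to Br) is clearly the more acidic, so the weak base should form only that phenoxide, which is then methylated.

Step 4
Reactants: 5 3-bromo-5-hydroxy-4-methoxybenzaldehyde
Product: 6 3-bromo-4-methoxy-5-(triisopropylsilyloxy)benzaldehyde
Conditions: TIPSCl (1.2 equiv), imidazole (2.5 equiv), DMF, rt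
Reagents that add atoms: triisopropylsilyl chloride, CC(C)[Si](Cl)(C(C)C)C(C)C
Why: Imidazole-promoted silylation of the only remaining phenol; TIPS is chosen because it withstands the acids of steps 6 and 8 and leaves under buffered fluoride.

Step 5
Reactants: 6 3-bromo-4-methoxy-5-(triisopropylsilyloxy)benzaldehyde
Product: 7 1-bromo-5-ethenyl-2-methoxy-3-(triisopropylsilyloxy)benzene
Conditions: MePPh3Br (1.3 equiv), KOtBu (1.2 equiv), THF, 0 °C, then 6, 0 °C to rt
Reagents that add atoms: methyltriphenylphosphonium bromide, C[P+](c1ccccc1)(c1ccccc1)c1ccccc1.[Br-]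
Why: Wittig methylenation of a non-enolisable aromatic aldehyde; the ylide is preformed with KOtBu, so no alkyllithium is present that could exchange the aryl bromide, and the silyl ether is left alone.

Step 6
Reactants: 3 2-(dimethoxymethyl)-5-(triisopropylsilyloxy)phenol; 7 1-bromo-5-ethenyl-2-methoxy-3-(triisopropylsilyloxy)benzene
Product: 9 (2S)-2-[3-bromo-4-methoxy-5-(triisopropylsilyloxy)phenyl]-4-methoxy-7-(triisopropylsilyloxy)chroman (both C4 epimers), via O-methyl oxocarbenium ion 8 (not isolated)
Conditions: IDPi acid [N,N'-bis(trifluoromethylsulfonyl) imidodiphosphorimidate of two like-configured 3,3'-bis(3,5-bis(trifluoromethyl)phenyl)-1,1'-bi-2-naphthol units] (5 mol %, whichever enantiomer delivers 2S), 5 Å MS, toluene, −40 °C; 3 added slowly to 7 (1.5 equiv)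
Reagents that add atoms: none
Why: Proposed new method: the acid protonates one acetal methoxy group of 3 and expels methanol (taken up by the sieves) to give cation 8, whose charge is shared by the OMe oxygen, the para C7 silyloxy group and the ortho phenol, and which stays ion-paired and hydrogen-bonded through its O–H to the chiral anion. The terminal CH2 of 7 attacks C4 (C3–C4 bond) while the phenol oxygen collapses onto the developing benzylic cation (O1–C2 bond), so ring C closes by a strongly asynchronous inverse-electron-demand oxa-[4+2] cycloaddition, four atoms (O1, C8a, C4a, C4) coming from the heterodiene and two (C2, C3) from the styrene, and ring A regains aromaticity. The closest known reaction types are the racemic Sc(OTf)3-catalysed coupling of salicylaldehydes, trimethyl orthoformate and styrenes to 4-methoxyflavans, the intramolecular [4+2] reaction of alkoxy ortho-quinone methides under confined imidodiphosphoric acids, and chiral phosphoric acid catalysed additions of styrenes to ortho-quinone methides from ortho-hydroxybenzyl alcohols; the intermolecular enantioselective reaction of an acetal-derived cation is the new element. C2 is controlled by the catalyst anion, whose pocket decides which styrene face meets the bound cation, whereas C4 forms without control, which is harmless because it becomes sp2 in step 9. Regiochemistry (aryl on C2) follows from styrene polarity, since only attack through CH2 produces a benzylic cation, and chemoselectivity is secured by bromine standing in for the more nucleophilic trisubstituted prenyl alkene and by the acetal ionising far more readily than the mono-ether product. The bromine and the 4'-methoxy group, twisted out of conjugation by its two ortho neighbours, make the C2 cation poor enough that the O1–C2 bond of 9 should not reionise, so the configuration should hold.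

Step 7
Reactants: 9 (2S)-2-[3-bromo-4-methoxy-5-(triisopropylsilyloxy)phenyl]-4-methoxy-7-(triisopropylsilyloxy)chroman (both C4 epimers); 10 tributyl(3-methylbut-2-enyl)stannane
Product: 11 (2S)-4-methoxy-2-[4-methoxy-3-(3-methylbut-2-enyl)-5-(triisopropylsilyloxy)phenyl]-7-(triisopropylsilyloxy)chroman (both C4 epimers)
Conditions: 10 (1.5 equiv), Pd(PPh3)4 (5 mol %), DMF, 90 °C; tin residues removed on K2CO3-doped silica
Reagents that add atoms: tributyl(3-methylbut-2-enyl)stannane (10), CCCC[Sn](CCCC)(CCCC)CC=C(C)C
Why: Stille coupling, in which zerovalent palladium inserts into C–Br, the allylstannane transmetalates and reductive elimination at the less hindered primary allyl terminus should give the linear prenyl arene; the neutral medium spares the silyl ethers and C4–OMe, and C2 cannot epimerise because no carbonyl group is present yet.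

Step 8
Reactants: 11 (2S)-4-methoxy-2-[4-methoxy-3-(3-methylbut-2-enyl)-5-(triisopropylsilyloxy)phenyl]-7-(triisopropylsilyloxy)chroman (both C4 epimers)
Product: 12 (2S)-2-[4-methoxy-3-(3-methylbut-2-enyl)-5-(triisopropylsilyloxy)phenyl]-7-(triisopropylsilyloxy)chroman-4-ol (both C4 epimers)
Conditions: TsOH·H2O (10 mol %), THF/H2O (4:1), dilute, rt to 40 °C
Reagents that add atoms: water, O
Why: SN1 solvolysis of a benzylic ether; the C4 cation is stabilised by O1 (ortho) and the C7 silyloxy group (para), so catalytic acid ionises only this ether and the large excess of water drives the exchange to the alcohol, with C2 untouched.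

Step 9
Reactants: 12 (2S)-2-[4-methoxy-3-(3-methylbut-2-enyl)-5-(triisopropylsilyloxy)phenyl]-7-(triisopropylsilyloxy)chroman-4-ol (both C4 epimers)
Product: 13 (2S)-2-[4-methoxy-3-(3-methylbut-2-enyl)-5-(triisopropylsilyloxy)phenyl]-7-(triisopropylsilyloxy)chroman-4-one
Conditions: Dess–Martin periodinane (1.3 equiv), NaHCO3 (5 equiv), CH2Cl2, 0 °C to rt
Reagents that add atoms: none
Why: Dess–Martin oxidation under bicarbonate buffer merges both C4 epimers into one ketone without touching the prenyl alkene or the silyl ethers, and without a base strong enough to open ring C.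

Step 10
Reactants: 13 (2S)-2-[4-methoxy-3-(3-methylbut-2-enyl)-5-(triisopropylsilyloxy)phenyl]-7-(triisopropylsilyloxy)chroman-4-one
Product: 14 erylatissin C, (2S)-7-hydroxy-2-[3-hydroxy-4-methoxy-5-(3-methylbut-2-enyl)phenyl]chroman-4-one
Conditions: TBAF (2.2 equiv), AcOH (2.5 equiv), THF, 0 °C
Reagents that add atoms: none
Why: Fluoride desilylation of both aryl silyl ethers; acetic acid protonates the phenoxides as they form, which keeps the medium below the basicity at which a flavanone opens to its chalcone (retro-oxa-Michael) and loses the C2 configuration.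

Compound list
1 | 2,4-dihydroxybenzaldehyde | O=Cc1ccc(O)cc1O | starting material
2 | 2-hydroxy-4-(triisopropylsilyloxy)benzaldehyde | O=Cc1ccc(O[Si](C(C)C)(C(C)C)C(C)C)cc1O | intermediate
3 | 2-(dimethoxymethyl)-5-(triisopropylsilyloxy)phenol | COC(OC)c1ccc(O[Si](C(C)C)(C(C)C)C(C)C)cc1O | intermediate
4 | 3-bromo-4,5-dihydroxybenzaldehyde | O=Cc1cc(O)c(O)c(Br)c1 | starting material
5 | 3-bromo-5-hydroxy-4-methoxybenzaldehyde | O=Cc1cc(O)c(OC)c(Br)c1 | intermediate
6 | 3-bromo-4-methoxy-5-(triisopropylsilyloxy)benzaldehyde | O=Cc1cc(Br)c(OC)c(O[Si](C(C)C)(C(C)C)C(C)C)c1 | intermediate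
7 | 1-bromo-5-ethenyl-2-methoxy-3-(triisopropylsilyloxy)benzene | C=Cc1cc(Br)c(OC)c(O[Si](C(C)C)(C(C)C)C(C)C)c1 | intermediate
8 | O-methyl oxocarbenium ion of 2-hydroxy-4-(triisopropylsilyloxy)benzaldehyde, ion pair with the catalyst anion | C[O+]=Cc1ccc(O[Si](C(C)C)(C(C)C)C(C)C)cc1O | intermediate
9 | (2S)-2-[3-bromo-4-methoxy-5-(triisopropylsilyloxy)phenyl]-4-methoxy-7-(triisopropylsilyloxy)chroman, both C4 epimers | COC1C[C@@H](c2cc(Br)c(OC)c(O[Si](C(C)C)(C(C)C)C(C)C)c2)Oc2cc(O[Si](C(C)C)(C(C)C)C(C)C)ccc21 | intermediate
10 | tributyl(3-methylbut-2-enyl)stannane | CCCC[Sn](CCCC)(CCCC)CC=C(C)C | starting material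
11 | (2S)-4-methoxy-2-[4-methoxy-3-(3-methylbut-2-enyl)-5-(triisopropylsilyloxy)phenyl]-7-(triisopropylsilyloxy)chroman, both C4 epimers | COC1C[C@@H](c2cc(CC=C(C)C)c(OC)c(O[Si](C(C)C)(C(C)C)C(C)C)c2)Oc2cc(O[Si](C(C)C)(C(C)C)C(C)C)ccc21 | intermediate
12 | (2S)-2-[4-methoxy-3-(3-methylbut-2-enyl)-5-(triisopropylsilyloxy)phenyl]-7-(triisopropylsilyloxy)chroman-4-ol, both C4 epimers | OC1C[C@@H](c2cc(CC=C(C)C)c(OC)c(O[Si](C(C)C)(C(C)C)C(C)C)c2)Oc2cc(O[Si](C(C)C)(C(C)C)C(C)C)ccc21 | intermediate
13 | (2S)-2-[4-methoxy-3-(3-methylbut-2-enyl)-5-(triisopropylsilyloxy)phenyl]-7-(triisopropylsilyloxy)chroman-4-one | O=C1C[C@@H](c2cc(CC=C(C)C)c(OC)c(O[Si](C(C)C)(C(C)C)C(C)C)c2)Oc2cc(O[Si](C(C)C)(C(C)C)C(C)C)ccc21 | intermediate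
14 | erylatissin C, (2S)-7-hydroxy-2-[3-hydroxy-4-methoxy-5-(3-methylbut-2-enyl)phenyl]chroman-4-one | COc1c(O)cc([C@@H]2CC(=O)c3ccc(O)cc3O2)cc1CC=C(C)C | target

Total step count: 10. Longest linear sequence: 8 (steps 3 to 10).

Steps most likely to fail

Step 6. Three things may go wrong. Facial discrimination may be poor because two bulky partners may not sit well in the catalyst pocket. Addition may be slow because the 4-methoxy group of the styrene is twisted out of conjugation. The acid may also oligomerise the styrene. The fallback sets out from 3 and 7 and replaces asymmetric catalysis by a late resolution, all by known chemistry.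
- Sc(OTf)3 (10 mol %) in CH2Cl2 at rt, the established racemic Lewis-acid cycloaddition, should give the racemic bromo-4-methoxyflavan F1.
- The conditions of steps 7, 8 and 9 then lead through the racemic prenyl 4-methoxyflavan F2 and the racemic flavan-4-ol F3 to the racemic flavanone F4.
- F4 is resolved kinetically by Noyori asymmetric transfer hydrogenation with RuCl(p-cymene)[(R,R)-TsDPEN], HCO2H/Et3N, EtOAc, rt, stopped near half conversion.
- This should reduce the 2R enantiomer to the (2R,4R)-cis-flavan-4-ol F5 and leave the 2S ketone. Chromatography separates that ketone, which is 13, where the route is rejoined.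

Step 8. The C4 cation may lose a proton from C3, it may condense in Friedel–Crafts fashion with ring A of a second molecule, or the acid may attack the prenyl alkene. The fallback sets out from 9 and replaces ionisation by oxidation.
- DDQ in CH2Cl2/pH 7 buffer at 0 °C abstracts hydride from C4–H, as in the oxidative cleavage of 2,4-dimethoxybenzyl ethers.
- Water then adds and methanol leaves, which should give the (2S)-bromoflavanone F6 directly.
- This is done before prenylation, so that the oxidant never meets the doubly activated ArCH2–CH=C position.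
- Stille coupling of F6 with 10 (Pd(PPh3)4, toluene, 100 °C, amine-free to protect C2) comes back to the route at 13.

Step 7. Oxidative addition into the hindered, electron-rich bromide may be slow, coupling may occur through the tertiary allyl terminus, or the alkene may migrate into conjugation at high temperature. The fallback sets out from 9 and inverts the polarity of ring B.
- Bromine–lithium exchange with n-BuLi in THF at −78 °C should give the aryllithium F7. This is possible because 9 has no carbonyl group and no acidic proton, and because the silyloxy group is not ortho to the metalated carbon.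
- F7 is alkylated with prenyl bromide in the presence of CuBr·SMe2 (10 mol %), −78 to 0 °C, and the route is rejoined at 11.

Further compounds
F1 | step 6 | racemic 2-[3-bromo-4-methoxy-5-(triisopropylsilyloxy)phenyl]-4-methoxy-7-(triisopropylsilyloxy)chroman | COC1CC(c2cc(Br)c(OC)c(O[Si](C(C)C)(C(C)C)C(C)C)c2)Oc2cc(O[Si](C(C)C)(C(C)C)C(C)C)ccc21
F2 | step 6 | racemic 4-methoxy-2-[4-methoxy-3-(3-methylbut-2-enyl)-5-(triisopropylsilyloxy)phenyl]-7-(triisopropylsilyloxy)chroman | COC1CC(c2cc(CC=C(C)C)c(OC)c(O[Si](C(C)C)(C(C)C)C(C)C)c2)Oc2cc(O[Si](C(C)C)(C(C)C)C(C)C)ccc21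
F3 | step 6 | racemic 2-[4-methoxy-3-(3-methylbut-2-enyl)-5-(triisopropylsilyloxy)phenyl]-7-(triisopropylsilyloxy)chroman-4-ol | OC1CC(c2cc(CC=C(C)C)c(OC)c(O[Si](C(C)C)(C(C)C)C(C)C)c2)Oc2cc(O[Si](C(C)C)(C(C)C)C(C)C)ccc21
F4 | step 6 | racemic 2-[4-methoxy-3-(3-methylbut-2-enyl)-5-(triisopropylsilyloxy)phenyl]-7-(triisopropylsilyloxy)chroman-4-one | O=C1CC(c2cc(CC=C(C)C)c(OC)c(O[Si](C(C)C)(C(C)C)C(C)C)c2)Oc2cc(O[Si](C(C)C)(C(C)C)C(C)C)ccc21
F5 | step 6 | (2R,4R)-2-[4-methoxy-3-(3-methylbut-2-enyl)-5-(triisopropylsilyloxy)phenyl]-7-(triisopropylsilyloxy)chroman-4-ol | O[C@@H]1C[C@H](c2cc(CC=C(C)C)c(OC)c(O[Si](C(C)C)(C(C)C)C(C)C)c2)Oc2cc(O[Si](C(C)C)(C(C)C)C(C)C)ccc21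
F6 | step 8 | (2S)-2-[3-bromo-4-methoxy-5-(triisopropylsilyloxy)phenyl]-7-(triisopropylsilyloxy)chroman-4-one | O=C1C[C@@H](c2cc(Br)c(OC)c(O[Si](C(C)C)(C(C)C)C(C)C)c2)Oc2cc(O[Si](C(C)C)(C(C)C)C(C)C)ccc21
F7 | step 7 | (2S)-2-[3-lithio-4-methoxy-5-(triisopropylsilyloxy)phenyl]-4-methoxy-7-(triisopropylsilyloxy)chroman, both C4 epimers | COC1C[C@@H](c2cc([Li])c(OC)c(O[Si](C(C)C)(C(C)C)C(C)C)c2)Oc2cc(O[Si](C(C)C)(C(C)C)C(C)C)ccc21
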